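The route rests on disconnecting two bonds around C8: C8–C9 (the methyl) and C7–ring A. Because C8 carries a methyl group and a methylene (C7) attached to ring A, a terminal alkene C7=C8 can be methylaluminated enantioselectively by a chiral zirconocene and the resulting primary C7–metal bond arylated under palladium in the same flask; one operation thus sets the C8 configuration and joins the two aryl halves. The substrate for this step is the (R)-2-methylbut-3-enyl arene bearing benzyl-protected ring B, whose C8' centre comes from a copper-catalysed asymmetric allylic methylation; ring A enters as a dibenzylated aryl triflate, and hydrogenolysis of three benzyl ethers completes sauriol B.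

Key step: step 7

Remark: lignan numbering is used (ring A = 3-methoxy-4,5-dioxygenated ring on C7, ring B = syringyl ring on C7'); the target SMILES corresponds to (8R,8'R). The enantiomers of (NMI)2ZrCl2 and of Taniaphos are defined by their sense of induction on the model substrates named in steps 3 and 7, and that sense governs if a supplier's sign or descriptor differs.

Step 1
Reactants: 1 4-allyl-2,6-dimethoxyphenol
Product: 2 5-allyl-2-(benzyloxy)-1,3-dimethoxybenzene
Conditions: BnBr (1.2 equiv), K2CO3 (2 equiv), DMF, 60 °C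
Reagents that add atoms: benzyl bromide, BrCc1ccccc1
Why: Williamson ether synthesis, in which the phenoxide formed with K2CO3 is alkylated at oxygen by benzyl bromide while the allyl group is inert.

Step 2
Reactants: 2 5-allyl-2-(benzyloxy)-1,3-dimethoxybenzene; 3 (E)-1,4-dibromobut-2-ene
Product: 4 (E)-2-(benzyloxy)-5-(4-bromobut-2-en-1-yl)-1,3-dimethoxybenzene
Conditions: 3 (3 equiv), second-generation Grubbs catalyst RuCl2(=CHPh)(PCy3)(H2IMes) (3 mol%), 1,4-benzoquinone (10 mol%), CH2Cl2, 40 °C
Reagents that add atoms: none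
Why: Olefin cross-metathesis of a terminal alkene with an excess of a symmetrical internal allylic dibromide should give the thermodynamically favoured E allylic bromide, with the aryl ethers and the C–Br bond inert to the ruthenium carbene and benzoquinone suppressing double-bond migration towards ring B.

Step 3
Reactants: 4 (E)-2-(benzyloxy)-5-(4-bromobut-2-en-1-yl)-1,3-dimethoxybenzene
Product: 5 (R)-2-(benzyloxy)-1,3-dimethoxy-5-(2-methylbut-3-en-1-yl)benzene
Conditions: MeMgBr (1.2 equiv, Et2O), CuBr·SMe2 (3 mol%), (R,R)-Taniaphos (3.5 mol%), CH2Cl2, −78 °C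
Reagents that add atoms: methylmagnesium bromide, C[Mg]Br
Why: Copper-catalysed asymmetric allylic alkylation (SN2′), in which the chiral monovalent copper–diphosphine methyl complex adds to the allylic bromide and delivers methyl to the γ-carbon C8' to give the branched alkene, the ligand enantiomer (the one that converts cinnamyl bromide into (S)-3-phenylbut-1-ene) fixing the face so that C8' is R here, where CH2Ar ranks below vinyl.

Step 4
Reactants: 6 5-hydroxyvanillin (3,4-dihydroxy-5-methoxybenzaldehyde)
Product: 7 3,4-bis(benzyloxy)-5-methoxybenzaldehyde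
Conditions: BnBr (2.5 equiv), K2CO3 (3 equiv), DMF, 60 °C
Reagents that add atoms: benzyl bromide, BrCc1ccccc1
Why: Double Williamson etherification of the two catechol hydroxyls, to which the aldehyde is stable.

Step 5
Reactants: 7 3,4-bis(benzyloxy)-5-methoxybenzaldehyde
Product: 9 3,4-bis(benzyloxy)-5-methoxyphenol, via aryl formate 8 (not isolated)
Conditions: mCPBA (1.3 equiv), CH2Cl2, 0 °C to rt; aqueous NaHCO3 wash; crude formate, K2CO3 (cat.), MeOH, rt
Reagents that add atoms: 3-chloroperbenzoic acid (mCPBA), OOC(=O)c1cccc(Cl)c1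
Why: Baeyer–Villiger (Dakin-type) oxidation, in which the electron-rich trialkoxyaryl group migrates in the Criegee adduct to give the aryl formate, which mild methanolysis cleaves to the phenol without touching the benzyl ethers.

Step 6
Reactants: 9 3,4-bis(benzyloxy)-5-methoxyphenol
Product: 10 3,4-bis(benzyloxy)-5-methoxyphenyl trifluoromethanesulfonate
Conditions: Tf2O (1.2 equiv), pyridine (2 equiv), CH2Cl2, 0 °C
Reagents that add atoms: trifluoromethanesulfonic anhydride, O=S(=O)(OS(=O)(=O)C(F)(F)F)C(F)(F)F
Why: O-Sulfonylation of a phenol with triflic anhydride and pyridine is general and leaves the aryl ethers untouched.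

Step 7
Reactants: 5 (R)-2-(benzyloxy)-1,3-dimethoxy-5-(2-methylbut-3-en-1-yl)benzene; 10 3,4-bis(benzyloxy)-5-methoxyphenyl trifluoromethanesulfonate; 11 trimethylaluminium
Product: 14 tri-O-benzyl sauriol B, via alkyldimethylalane 12 (not isolated), via alkylzinc triflate 13 (not isolated)
Conditions: Me3Al (2.5 equiv), (+)-(NMI)2ZrCl2 [bis(1-neomenthylindenyl)zirconium dichloride, the enantiomer that gives (S)-2-methylalkan-1-ols from 1-alkenes] (5 mol%), methylaluminoxane (MeAlO)n (0.3 equiv), CH2Cl2, 0 °C to rt; volatiles and excess Me3Al removed in vacuo; Zn(OTf)2 (1.1 equiv), DMF, 70 °C; 10 (3 equiv), PdCl2(DPEphos) (5 mol%), i-Bu2AlH (10 mol%), DMF, rt to 60 °C; 1 M HCl work-up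
Reagents that add atoms: none
Why: A methylzirconocene cation, formed from the chiral dichloride and Me3Al, adds across C7=C8 so that the new methyl C9 ends on C8 and zirconium on the terminal carbon, transmetallation to aluminium frees alane 12 and returns Zr–Me to the cycle, and after the surplus Me3Al is stripped Zn(OTf)2 takes the C7 alkyl group onto zinc (13), which is coupled with 10 by zerovalent palladium (generated from PdCl2(DPEphos) and i-Bu2AlH) through oxidative addition into the C–OTf bond, transmetallation and reductive elimination. The closest known reaction type is the zirconium-catalysed asymmetric carboalumination of 1-alkenes run in one pot with a Negishi coupling through zinc, applied here to an α-branched alkene and an aryl triflate. No ring is closed. The single new stereocentre, C8, is set by the zirconocene: the face attacked is the one that gives (S)-2-methylalkan-1-ols from simple 1-alkenes, which reads as 8R here because C8' outranks C7, whereas CH2OH outranks the chain in the alkanols. The step needs methyl-to-C8 regiochemistry, secured because the monosubstituted alkene is the only reactive site, face selectivity that dominates whatever intrinsic preference the neighbouring C8' centre exerts (any 8S,8'R diastereomer is to be removed from 14 by chromatography or crystallisation), and transfer of the alkyl group in competition with the aluminium-bound methyls, which is the reason for removing Me3Al and using surplus 10. The coupling takes place at an unsubstituted CH2, so neither stereocentre can erode, and because C8' and C8 are set by two independent catalysts the enantiomeric purity of the 8R,8'R isomer should exceed that of either single step.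

Step 8
Reactants: 14 tri-O-benzyl sauriol B
Product: 15 sauriol B
Conditions: H2 (1 atm), Pd/C (10 wt%), EtOAc/MeOH, rt
Reagents that add atoms: none
Why: Catalytic hydrogenolysis cleaves the three benzyl aryl ethers, while the methyl ethers, the arenes and the two non-benzylic sp3 stereocentres are not affected.

Compound list
1 | 4-allyl-2,6-dimethoxyphenol | C=CCc1cc(OC)c(O)c(OC)c1 | starting material
2 | 5-allyl-2-(benzyloxy)-1,3-dimethoxybenzene | C=CCc1cc(OC)c(OCc2ccccc2)c(OC)c1 | intermediate
3 | (E)-1,4-dibromobut-2-ene | BrC/C=C/CBr | starting material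
4 | (E)-2-(benzyloxy)-5-(4-bromobut-2-en-1-yl)-1,3-dimethoxybenzene | BrC/C=C/Cc1cc(OC)c(OCc2ccccc2)c(OC)c1 | intermediate
5 | (R)-2-(benzyloxy)-1,3-dimethoxy-5-(2-methylbut-3-en-1-yl)benzene | C=C[C@H](C)Cc1cc(OC)c(OCc2ccccc2)c(OC)c1 | intermediate
6 | 5-hydroxyvanillin (3,4-dihydroxy-5-methoxybenzaldehyde) | COc1cc(C=O)cc(O)c1O | starting material
7 | 3,4-bis(benzyloxy)-5-methoxybenzaldehyde | COc1cc(C=O)cc(OCc2ccccc2)c1OCc1ccccc1 | intermediate
8 | 3,4-bis(benzyloxy)-5-methoxyphenyl formate | COc1cc(OC=O)cc(OCc2ccccc2)c1OCc1ccccc1 | intermediate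
9 | 3,4-bis(benzyloxy)-5-methoxyphenol | COc1cc(O)cc(OCc2ccccc2)c1OCc1ccccc1 | intermediate
10 | 3,4-bis(benzyloxy)-5-methoxyphenyl trifluoromethanesulfonate | COc1cc(OS(=O)(=O)C(F)(F)F)cc(OCc2ccccc2)c1OCc1ccccc1 | intermediate
11 | trimethylaluminium | C[Al](C)C | starting material
12 | [(2S,3R)-4-(4-(benzyloxy)-3,5-dimethoxyphenyl)-2,3-dimethylbutyl]dimethylalane (Al on C7; same spatial arrangement at C8 and C8' as in 14) | C[Al](C)C[C@@H](C)[C@H](C)Cc1cc(OC)c(OCc2ccccc2)c(OC)c1 | intermediate
13 | [(2S,3R)-4-(4-(benzyloxy)-3,5-dimethoxyphenyl)-2,3-dimethylbutyl]zinc trifluoromethanesulfonate | FC(F)(F)S(=O)(=O)O[Zn]C[C@@H](C)[C@H](C)Cc1cc(OC)c(OCc2ccccc2)c(OC)c1 | intermediate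
14 | tri-O-benzyl sauriol B, 1,2-bis(benzyloxy)-5-[(2R,3R)-4-(4-(benzyloxy)-3,5-dimethoxyphenyl)-2,3-dimethylbutyl]-3-methoxybenzene | COc1cc(C[C@@H](C)[C@H](C)Cc2cc(OC)c(OCc3ccccc3)c(OC)c2)cc(OCc2ccccc2)c1OCc1ccccc1 | intermediate
15 | sauriol B, 5-[(2R,3R)-4-(4-hydroxy-3,5-dimethoxyphenyl)-2,3-dimethylbutyl]-3-methoxybenzene-1,2-diol | COc1cc(C[C@@H](C)[C@H](C)Cc2cc(OC)c(O)c(OC)c2)cc(O)c1O | target

Total step count: 8. Longest linear sequence: 5 steps (steps 1, 2, 3, 7, 8 from 1, or steps 4, 5, 6, 7, 8 from 6).

Steps most likely to fail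

Step 7. Insertion of the α-branched alkene may be slow or only moderately face-selective. Aluminium-bound methyl groups may be transferred to palladium in competition with the alkyl group. Oxidative addition of the electron-rich aryl triflate may lag behind. The fallback sets out from 5 and returns to the route at 14. The carboalumination is run alone under the same zirconocene and the alane 12 is oxidised with dry O2 and worked up with dilute HCl to give (2S,3R)-4-[4-(benzyloxy)-3,5-dimethoxyphenyl]-2,3-dimethylbutan-1-ol F1, at which stage the C8 epimer should be separable by chromatography. Iodination (I2, PPh3, imidazole, CH2Cl2) gives 2-(benzyloxy)-5-[(2R,3S)-4-iodo-2,3-dimethylbutyl]-1,3-dimethoxybenzene F2. Zinc insertion (Zn dust, LiCl, THF) gives [(2S,3R)-4-(4-(benzyloxy)-3,5-dimethoxyphenyl)-2,3-dimethylbutyl]zinc iodide F3. A separate Negishi coupling with 10 (Pd(OAc)2, SPhos, THF, 50 °C) then gives 14, with near-equimolar partners and no methyl groups on the metal.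

Step 3. Uncatalysed or linear (SN2) attack by the Grignard reagent, or Z-alkene carried over from step 2, may erode the regio- and enantioselectivity of the allylic methylation. The fallback sets out from 2 and returns at 5. Methylalumination of the plain allyl arene 2 (Me3Al, (−)-(NMI)2ZrCl2, the enantiomer that gives (R)-2-methylalkan-1-ols, CH2Cl2) gives [(R)-3-(4-(benzyloxy)-3,5-dimethoxyphenyl)-2-methylpropyl]dimethylalane F4, which is not isolated. Oxidation with O2 gives (R)-3-[4-(benzyloxy)-3,5-dimethoxyphenyl]-2-methylpropan-1-ol F5, whose enantiomeric purity can be raised by lipase-catalysed acetylation of the minor enantiomer. Dess–Martin oxidation (NaHCO3, CH2Cl2, 0 °C) gives (R)-3-[4-(benzyloxy)-3,5-dimethoxyphenyl]-2-methylpropanal F6, and Wittig methylenation (Ph3P=CH2, THF, −78 °C) gives 5.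

Step 2. Double-bond migration of the allyl arene into conjugation, homodimerisation, and incomplete E selectivity may all reduce the quality of the allylic bromide. The fallback sets out from 2 and returns at 4. Dihydroxylation (OsO4 cat., N-methylmorpholine N-oxide, acetone/H2O) gives 3-[4-(benzyloxy)-3,5-dimethoxyphenyl]propane-1,2-diol F7 (racemic, used crude). Periodate cleavage (NaIO4, THF/H2O) gives 2-[4-(benzyloxy)-3,5-dimethoxyphenyl]acetaldehyde F8. Wittig olefination with the stabilised ylide Ph3P=CHCO2Et (CH2Cl2, rt, base-free) gives ethyl (E)-4-[4-(benzyloxy)-3,5-dimethoxyphenyl]but-2-enoate F9. Reduction with i-Bu2AlH (CH2Cl2, −78 °C) gives (E)-4-[4-(benzyloxy)-3,5-dimethoxyphenyl]but-2-en-1-ol F10, and Appel bromination (CBr4, PPh3, CH2Cl2, 0 °C) gives 4 with defined E geometry.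

Further compounds
F1 | step 7 | (2S,3R)-4-[4-(benzyloxy)-3,5-dimethoxyphenyl]-2,3-dimethylbutan-1-ol | OC[C@@H](C)[C@H](C)Cc1cc(OC)c(OCc2ccccc2)c(OC)c1
F2 | step 7 | 2-(benzyloxy)-5-[(2R,3S)-4-iodo-2,3-dimethylbutyl]-1,3-dimethoxybenzene | IC[C@@H](C)[C@H](C)Cc1cc(OC)c(OCc2ccccc2)c(OC)c1
F3 | step 7 | [(2S,3R)-4-(4-(benzyloxy)-3,5-dimethoxyphenyl)-2,3-dimethylbutyl]zinc iodide | I[Zn]C[C@@H](C)[C@H](C)Cc1cc(OC)c(OCc2ccccc2)c(OC)c1
F4 | step 3 | [(R)-3-(4-(benzyloxy)-3,5-dimethoxyphenyl)-2-methylpropyl]dimethylalane | C[Al](C)C[C@H](C)Cc1cc(OC)c(OCc2ccccc2)c(OC)c1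
F5 | step 3 | (R)-3-[4-(benzyloxy)-3,5-dimethoxyphenyl]-2-methylpropan-1-ol | OC[C@H](C)Cc1cc(OC)c(OCc2ccccc2)c(OC)c1
F6 | step 3 | (R)-3-[4-(benzyloxy)-3,5-dimethoxyphenyl]-2-methylpropanal | O=C[C@H](C)Cc1cc(OC)c(OCc2ccccc2)c(OC)c1
F7 | step 2 | 3-[4-(benzyloxy)-3,5-dimethoxyphenyl]propane-1,2-diol (racemic) | OCC(O)Cc1cc(OC)c(OCc2ccccc2)c(OC)c1
F8 | step 2 | 2-[4-(benzyloxy)-3,5-dimethoxyphenyl]acetaldehyde | O=CCc1cc(OC)c(OCc2ccccc2)c(OC)c1
F9 | step 2 | ethyl (E)-4-[4-(benzyloxy)-3,5-dimethoxyphenyl]but-2-enoate | CCOC(=O)/C=C/Cc1cc(OC)c(OCc2ccccc2)c(OC)c1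
F10 | step 2 | (E)-4-[4-(benzyloxy)-3,5-dimethoxyphenyl]but-2-en-1-ol | OC/C=C/Cc1cc(OC)c(OCc2ccccc2)c(OC)c1
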